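**Retrosynthetic overview**
- The oxolane C2–O bond is made last: a guaiacyl p-quinone methide, formed from an open tetraol, is trapped by a primary hydroxyl (oxolane = second ring formed).
- The tetraol comes from LiAlH4 reduction of an all-trans γ-aryl-α-[aryl(hydroxy)methyl] paraconic acid (γ-lactone = first ring formed, opened later).
- That lactone acid comes from a trans-selective dianion aldol of a trans-γ-aryl paraconic acid with silyl-protected vanillin.
- Key step: a catalytic enantioselective Mukaiyama aldol–lactonisation of aromatic, C2v-symmetric 2,5-bis(trimethylsilyloxy)furan (from succinic anhydride) with 3,4-bis(benzyloxy)benzaldehyde. It breaks the furan's aromaticity and symmetry and sets the carbinol and the adjacent centre.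
- Ring order: γ-lactone, reductive opening, oxolane, then debenzylation.

Assumption: the two carbinol epimers formed in the second aldol are carried together under one number (SMILES leaves that centre open) because the quinone methide step erases it; reagents named only under Conditions are commercial.

**Step 1**
Reactants: 1 succinic anhydride
Product: 2 2,5-bis(trimethylsilyloxy)furan
Conditions: Me3SiCl (2.5 equiv), Et3N (2.5 equiv), ZnCl2 (5 mol %), MeCN, 25 to 45 °C; distil
Reagents that add atoms: chlorotrimethylsilane, C[Si](C)(C)Cl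
Why: Double O-silylation by soft enolisation of the anhydride is driven by formation of the aromatic 2,5-dioxyfuran, and no stereocentre is formed.

**Step 2**
Reactants: 2 2,5-bis(trimethylsilyloxy)furan; 3 3,4-bis(benzyloxy)benzaldehyde
Product: 5 (2R,3R)-2-[3,4-bis(benzyloxy)phenyl]-5-oxotetrahydrofuran-3-carboxylic acid, via silyl aldol adduct 4 (not isolated)
Conditions: 2 (1.5 equiv), acyloxyborane from (2R,3R)-2-O-(2,6-diisopropoxybenzoyl)tartaric acid and BH3·THF (20 mol %), EtCN, −78 °C; then 1 M HCl, THF, 0 °C to rt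
Reagents that add atoms: none
Why: Proposed new method: an enantioselective Mukaiyama aldol in which the chiral acyloxyborane binds the aldehyde and C3 of the electron-rich furan attacks through an open, extended transition state (the closest known reaction type, the acyloxyborane-catalysed Mukaiyama aldol of ketene silyl acetals with aromatic aldehydes, is syn-selective whatever the enol geometry, and the racemic TiCl4-mediated condensation of this furan with aldehydes to paraconic acids is known), so that Re-face attack sets the (R)-carbinol, the syn topicity sets the neighbouring centre, and acidic work-up desilylates and lets the new hydroxyl open the anhydride to the trans γ-lactone acid; the catalyst antipode from (2S,3S)-tartaric acid is used if the facial sense proves opposite.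

**Step 3**
Reactants: 6 vanillin
Product: 7 4-(tert-butyldimethylsilyloxy)-3-methoxybenzaldehyde
Conditions: tBuMe2SiCl (1.1 equiv), imidazole (2 equiv), DMF, rt
Reagents that add atoms: tert-butyldimethylsilyl chloride, CC(C)(C)[Si](C)(C)Cl
Why: Imidazole-promoted silylation of the phenol masks its acidity for the enolate step, and no stereocentre is formed.

**Step 4**
Reactants: 5 (2R,3R)-2-[3,4-bis(benzyloxy)phenyl]-5-oxotetrahydrofuran-3-carboxylic acid; 7 4-(tert-butyldimethylsilyloxy)-3-methoxybenzaldehyde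
Product: 8 (2R,3R,4S)-2-[3,4-bis(benzyloxy)phenyl]-4-{[4-(tert-butyldimethylsilyloxy)-3-methoxyphenyl](hydroxy)methyl}-5-oxotetrahydrofuran-3-carboxylic acid (both carbinol epimers)
Conditions: LiN(SiMe3)2 (2.3 equiv), THF, −78 °C; 7 (1.2 equiv), −78 °C; AcOH, −78 °C
Reagents that add atoms: none
Why: Aldol addition of the carboxylate/lactone-enolate dianion (the carboxylate blocks deprotonation next to it) takes the aldehyde on the enolate face anti to the adjacent carboxylate, so the new ring centre is trans, while the carbinol centre forms as a mixture that step 6 erases.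

**Step 5**
Reactants: 8 (2R,3R,4S)-lactone acid from step 4
Product: 10 (1R,2S,3R)-1-[3,4-bis(benzyloxy)phenyl]-4-(4-hydroxy-3-methoxyphenyl)-2,3-bis(hydroxymethyl)butane-1,4-diol (C4 epimers), via silyl tetraol 9 (not isolated)
Conditions: LiAlH4 (5 equiv), THF, 0 °C to rt; aqueous NaOH work-up; then Bu4NF (1.2 equiv), THF, 0 °C; NH4Cl (aq)
Reagents that add atoms: none
Why: Hydride reduction turns lactone and carboxylate into the primary alcohols without touching a stereocentre, and fluoride then cleaves the aryl silyl ether (and any silyl group that migrated) to free the phenol.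

**Step 6**
Reactants: 10 (1R,2S,3R)-phenol tetraol from step 5
Product: 12 4-[(2S,3R,4S)-4-{(R)-[3,4-bis(benzyloxy)phenyl](hydroxy)methyl}-3-(hydroxymethyl)tetrahydrofuran-2-yl]-2-methoxyphenol, via quinone methide 11 (not isolated)
Conditions: (PhO)2P(O)OH (10 mol %), MeCN, 30 °C
Reagents that add atoms: none
Why: The weak Brønsted acid dehydrates only the p-hydroxybenzylic alcohol to a p-quinone methide (the O-benzylated benzylic alcohol cannot form one), and the hydroxymethyl on C2 closes the ring by rearomatising 5-exo oxa-1,6-addition, which is reversible, so the aryl group ends trans to C3 in the all-trans oxolane whichever carbinol epimer entered.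

**Step 7**
Reactants: 12 dibenzyl ether from step 6
Product: 13 4-{(R)-hydroxy[(3S,4R,5S)-4-(hydroxymethyl)-5-(4-hydroxy-3-methoxyphenyl)tetrahydrofuran-3-yl]methyl}benzene-1,2-diol (CNP0197133.1)
Conditions: H2 (1 atm), 10% Pd/C, EtOAc–MeOH, rt
Reagents that add atoms: none
Why: Neutral hydrogenolysis cleaves the two aryl benzyl ethers faster than the benzylic C–O bonds of the oxolane and the carbinol, and no stereocentre is touched.

**Compound list**
1 | succinic anhydride | O=C1CCC(=O)O1 | starting material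
2 | 2,5-bis(trimethylsilyloxy)furan | C[Si](C)(C)Oc1ccc(O[Si](C)(C)C)o1 | intermediate
3 | 3,4-bis(benzyloxy)benzaldehyde | O=Cc1ccc(OCc2ccccc2)c(OCc2ccccc2)c1 | starting material
4 | (3R)-3-{(R)-[3,4-bis(benzyloxy)phenyl](trimethylsilyloxy)methyl}-5-(trimethylsilyloxy)furan-2(3H)-one | O=C1OC(O[Si](C)(C)C)=C[C@@H]1[C@@H](O[Si](C)(C)C)c1ccc(OCc2ccccc2)c(OCc2ccccc2)c1 | intermediate (not isolated)
5 | (2R,3R)-2-[3,4-bis(benzyloxy)phenyl]-5-oxotetrahydrofuran-3-carboxylic acid | OC(=O)[C@@H]1CC(=O)O[C@H]1c1ccc(OCc2ccccc2)c(OCc2ccccc2)c1 | intermediate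
6 | vanillin | COc1cc(C=O)ccc1O | starting material
7 | 4-(tert-butyldimethylsilyloxy)-3-methoxybenzaldehyde | COc1cc(C=O)ccc1O[Si](C)(C)C(C)(C)C | intermediate
8 | (2R,3R,4S)-2-[3,4-bis(benzyloxy)phenyl]-4-{[4-(tert-butyldimethylsilyloxy)-3-methoxyphenyl](hydroxy)methyl}-5-oxotetrahydrofuran-3-carboxylic acid, carbinol centre open | OC(=O)[C@@H]1[C@@H](C(O)c2ccc(O[Si](C)(C)C(C)(C)C)c(OC)c2)C(=O)O[C@H]1c1ccc(OCc2ccccc2)c(OCc2ccccc2)c1 | intermediate
9 | (1R,2S,3R)-1-[3,4-bis(benzyloxy)phenyl]-4-[4-(tert-butyldimethylsilyloxy)-3-methoxyphenyl]-2,3-bis(hydroxymethyl)butane-1,4-diol, C4 open | OC[C@@H]([C@@H](O)c1ccc(OCc2ccccc2)c(OCc2ccccc2)c1)[C@H](CO)C(O)c1ccc(O[Si](C)(C)C(C)(C)C)c(OC)c1 | intermediate (not isolated)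
10 | (1R,2S,3R)-1-[3,4-bis(benzyloxy)phenyl]-4-(4-hydroxy-3-methoxyphenyl)-2,3-bis(hydroxymethyl)butane-1,4-diol, C4 open | OC[C@@H]([C@@H](O)c1ccc(OCc2ccccc2)c(OCc2ccccc2)c1)[C@H](CO)C(O)c1ccc(O)c(OC)c1 | intermediate
11 | 4-{(2R,3S,4R)-4-[3,4-bis(benzyloxy)phenyl]-4-hydroxy-2,3-bis(hydroxymethyl)butylidene}-2-methoxycyclohexa-2,5-dien-1-one | OC[C@@H]([C@@H](O)c1ccc(OCc2ccccc2)c(OCc2ccccc2)c1)[C@H](CO)C=C1C=CC(=O)C(OC)=C1 | intermediate (not isolated)
12 | 4-[(2S,3R,4S)-4-{(R)-[3,4-bis(benzyloxy)phenyl](hydroxy)methyl}-3-(hydroxymethyl)tetrahydrofuran-2-yl]-2-methoxyphenol | COc1cc([C@H]2OC[C@@H]([C@@H](O)c3ccc(OCc4ccccc4)c(OCc4ccccc4)c3)[C@@H]2CO)ccc1O | intermediate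
13 | 4-{(R)-hydroxy[(3S,4R,5S)-4-(hydroxymethyl)-5-(4-hydroxy-3-methoxyphenyl)tetrahydrofuran-3-yl]methyl}benzene-1,2-diol | COc1cc([C@H]2OC[C@@H]([C@@H](O)c3ccc(O)c(O)c3)[C@@H]2CO)ccc1O | target

**Step count**
Total steps: 7. Longest linear sequence: 6 (steps 1, 2, 4, 5, 6, 7); step 3 is a one-step side branch.

**Three steps most likely to fail, with fallbacks**

Step 2 is the main risk: the enantioselectivity and the syn topicity of an untested furan nucleophile are unproven. A cis lactone cannot be corrected by acid, because epimerisation at the benzylic carbon would erode the ee. The fallback sets out from 3 and comes back at 5.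
- (R)-4-Benzyl-1,3-oxazolidin-2-one is N-acylated with methyl 4-chloro-4-oxobutanoate (nBuLi, THF, −78 °C) to give methyl 4-[(4R)-4-benzyl-2-oxo-1,3-oxazolidin-3-yl]-4-oxobutanoate F1.
- Its dibutylboron Z-enolate (Bu2BOTf, iPr2NEt, CH2Cl2, −78 to 0 °C) adds to 3 in an Evans syn aldol through a closed chair to give methyl (3R,4R)-3-{[(4R)-4-benzyl-2-oxo-1,3-oxazolidin-3-yl]carbonyl}-4-[3,4-bis(benzyloxy)phenyl]-4-hydroxybutanoate F2.
- F2 lactonises in the flask with loss of methanol to (4R)-4-benzyl-3-{[(2R,3R)-2-[3,4-bis(benzyloxy)phenyl]-5-oxotetrahydrofuran-3-yl]carbonyl}-1,3-oxazolidin-2-one F3.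
- LiOH/H2O2 (THF–H2O, 0 °C) removes the auxiliary and gives 5.

Step 6 is the second risk: the benzylic secondary hydroxyl could attack instead (giving a 2,5-diaryloxolane), the other benzylic alcohol could ionise under acid, or Friedel–Crafts closure could give a tetralin. The fallback generates the same quinone methide oxidatively under neutral conditions; it sets out from 5 (with 7 as the source of the benzyl unit) and comes back at 11, which closes to 12.
- 7 is reduced with NaBH4 (MeOH, 0 °C) to [4-(tert-butyldimethylsilyloxy)-3-methoxyphenyl]methanol F4, and PBr3 (Et2O, 0 °C) gives [4-(bromomethyl)-2-methoxyphenoxy](tert-butyl)dimethylsilane F5.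
- The dianion of 5 (LiN(SiMe3)2, THF, −78 °C) is alkylated by F5 trans to the carboxylate to give (2R,3R,4R)-2-[3,4-bis(benzyloxy)phenyl]-4-[4-(tert-butyldimethylsilyloxy)-3-methoxybenzyl]-5-oxotetrahydrofuran-3-carboxylic acid F6.
- LiAlH4 gives (1R,2S,3R)-1-[3,4-bis(benzyloxy)phenyl]-3-[4-(tert-butyldimethylsilyloxy)-3-methoxybenzyl]-2-(hydroxymethyl)butane-1,4-diol F7, and Bu4NF frees (1R,2S,3R)-1-[3,4-bis(benzyloxy)phenyl]-3-(4-hydroxy-3-methoxybenzyl)-2-(hydroxymethyl)butane-1,4-diol F8.
- DDQ (1.0 equiv, CH2Cl2–dioxane, 0 °C) oxidises the free phenol of F8 to 11.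

Step 4 is the third risk: retro-aldol or poor conversion of the dilithio species. The fallback replaces the lithium aldol by an irreversible Lewis-acid Mukaiyama aldol; it sets out from 5 and comes back at 8.
- 5 is bis-silylated (LiN(SiMe3)2, 2.2 equiv, then Me3SiCl, THF, −78 °C) to trimethylsilyl (2R,3R)-2-[3,4-bis(benzyloxy)phenyl]-5-(trimethylsilyloxy)-2,3-dihydrofuran-3-carboxylate F9.
- F9 adds to 7 under BF3·OEt2 (CH2Cl2, −78 °C) anti to the ester group, and aqueous work-up gives 8.

**Further compounds**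
F1 | step 2 | methyl 4-[(4R)-4-benzyl-2-oxo-1,3-oxazolidin-3-yl]-4-oxobutanoate | COC(=O)CCC(=O)N1[C@H](Cc2ccccc2)COC1=O
F2 | step 2 | methyl (3R,4R)-3-{[(4R)-4-benzyl-2-oxo-1,3-oxazolidin-3-yl]carbonyl}-4-[3,4-bis(benzyloxy)phenyl]-4-hydroxybutanoate | COC(=O)C[C@@H](C(=O)N1[C@H](Cc2ccccc2)COC1=O)[C@@H](O)c1ccc(OCc2ccccc2)c(OCc2ccccc2)c1
F3 | step 2 | (4R)-4-benzyl-3-{[(2R,3R)-2-[3,4-bis(benzyloxy)phenyl]-5-oxotetrahydrofuran-3-yl]carbonyl}-1,3-oxazolidin-2-one | O=C(N1[C@H](Cc2ccccc2)COC1=O)[C@@H]1CC(=O)O[C@H]1c1ccc(OCc2ccccc2)c(OCc2ccccc2)c1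
F4 | step 6 | [4-(tert-butyldimethylsilyloxy)-3-methoxyphenyl]methanol | COc1cc(CO)ccc1O[Si](C)(C)C(C)(C)C
F5 | step 6 | [4-(bromomethyl)-2-methoxyphenoxy](tert-butyl)dimethylsilane | COc1cc(CBr)ccc1O[Si](C)(C)C(C)(C)C
F6 | step 6 | (2R,3R,4R)-2-[3,4-bis(benzyloxy)phenyl]-4-[4-(tert-butyldimethylsilyloxy)-3-methoxybenzyl]-5-oxotetrahydrofuran-3-carboxylic acid | OC(=O)[C@@H]1[C@@H](Cc2ccc(O[Si](C)(C)C(C)(C)C)c(OC)c2)C(=O)O[C@H]1c1ccc(OCc2ccccc2)c(OCc2ccccc2)c1
F7 | step 6 | (1R,2S,3R)-1-[3,4-bis(benzyloxy)phenyl]-3-[4-(tert-butyldimethylsilyloxy)-3-methoxybenzyl]-2-(hydroxymethyl)butane-1,4-diol | OC[C@@H]([C@@H](O)c1ccc(OCc2ccccc2)c(OCc2ccccc2)c1)[C@H](CO)Cc1ccc(O[Si](C)(C)C(C)(C)C)c(OC)c1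
F8 | step 6 | (1R,2S,3R)-1-[3,4-bis(benzyloxy)phenyl]-3-(4-hydroxy-3-methoxybenzyl)-2-(hydroxymethyl)butane-1,4-diol | OC[C@@H]([C@@H](O)c1ccc(OCc2ccccc2)c(OCc2ccccc2)c1)[C@H](CO)Cc1ccc(O)c(OC)c1
F9 | step 4 | trimethylsilyl (2R,3R)-2-[3,4-bis(benzyloxy)phenyl]-5-(trimethylsilyloxy)-2,3-dihydrofuran-3-carboxylate | C[Si](C)(C)OC(=O)[C@@H]1C=C(O[Si](C)(C)C)O[C@H]1c1ccc(OCc2ccccc2)c(OCc2ccccc2)c1
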